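**Strategy.** The benzene ring of the benzofuran is disconnected at C3a–C7a. Its substitution, with O1 on C7a para to the C5 methoxy group and the C6 oxygen and C7 allyl group between them, is a hydroquinone monoether pattern, which thermolysis of a squarate-derived 4-alkenyl-4-methoxycyclobutenone provides. One operation opens the four-membered ring to a dienylketene and closes the fully substituted arene, the three ring oxygens emerging differentiated as free hydroxyl (C7a), methyl ether (C5) and isopropyl ether (C6). The precursor is a cyclobutenone with allyl at C2, isopropoxy at C3 and, at C4, methoxy and a (1E,3E)-dienyl chain ending in the trimethoxyphenyl ring; the furan ring is closed afterwards through O1–C2.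

Key step: step 5

Remark on the chemistry: 3, 4, 12, 13, 15, 17 and 18 are racemic; 18 is drawn as the diastereomer from invertive oxirane opening, and its C2 epimer would dehydrate to the same benzofuran.

Step 1
Reactants: 1 diisopropyl squarate; 2 allylmagnesium bromide
Product: 5 3-allyl-4-isopropoxycyclobut-3-ene-1,2-dione, via bromomagnesium alkoxide 3 (not isolated), via tertiary carbinol 4 (not isolated)
Conditions: THF, −78 °C, 1 h; then 6 M aq. HCl, 0 °C → rt
Reagents that add atoms: water, O
Why: Grignard 1,2-addition to one squarate carbonyl, then acid-catalysed ionisation of the tertiary carbinol, hydrolysis of the isopropoxy-stabilised cyclobutenyl cation and loss of isopropanol, is the standard squarate route to 3-substituted 4-alkoxycyclobutenediones.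

Step 2
Reactants: 6 3,4,5-trimethoxybenzaldehyde; 7 propanal
Product: 9 (E)-2-methyl-3-(3,4,5-trimethoxyphenyl)prop-2-enal, via aldol adduct 8 (not isolated)
Conditions: KOH (1 equiv), MeOH, 0 °C → rt, slow addition of 7
Reagents that add atoms: none
Why: In this Claisen–Schmidt crossed aldol condensation the non-enolisable aryl aldehyde captures the propanal enolate, and E1cB dehydration of 8 gives the conjugated enal with the aryl group trans to the formyl group, the thermodynamically favoured E geometry.

Step 3
Reactants: 9 (E)-2-methyl-3-(3,4,5-trimethoxyphenyl)prop-2-enal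
Product: 10 5-[(1E,3E)-4-iodo-2-methylbuta-1,3-dien-1-yl]-1,2,3-trimethoxybenzene
Conditions: CrCl2 (6 equiv), CHI3 (2 equiv), THF/1,4-dioxane 1:6, 0 °C → rt, dark
Reagents that add atoms: iodoform, IC(I)I
Why: In the Takai iodo-olefination the geminal dichromium carbenoid from CHI3 and CrCl2 adds to the aldehyde and eliminates to the (E)-alkenyl iodide, the dioxane-rich medium reinforcing the E preference, while the existing trisubstituted alkene is untouched.

Step 4
Reactants: 10 5-[(1E,3E)-4-iodo-2-methylbuta-1,3-dien-1-yl]-1,2,3-trimethoxybenzene; 5 3-allyl-4-isopropoxycyclobut-3-ene-1,2-dione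
Product: 13 2-allyl-3-isopropoxy-4-methoxy-4-[(1E,3E)-3-methyl-4-(3,4,5-trimethoxyphenyl)buta-1,3-dienyl]cyclobut-2-en-1-one (racemic), via dienyllithium 11 (not isolated), via lithium alkoxide 12 (not isolated)
Conditions: t-BuLi (2.0 equiv), Et2O, −78 °C; cannulated into 5, THF, −78 °C; then MeOTf (3 equiv), −78 → 0 °C
Reagents that add atoms: methyl trifluoromethanesulfonate, COS(=O)(=O)C(F)(F)F
Why: Iodine–lithium exchange retains the alkene geometry, the alkenyllithium adds 1,2 to the ketone-like carbonyl next to the isopropoxy-bearing carbon (the other carbonyl is a deactivated vinylogous ester), and the lithium alkoxide is O-methylated in situ; the quaternary centre forms as a racemate and is erased in step 5.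

Step 5
Reactants: 13 2-allyl-3-isopropoxy-4-methoxy-4-[(1E,3E)-3-methyl-4-(3,4,5-trimethoxyphenyl)buta-1,3-dienyl]cyclobut-2-en-1-one
Product: 16 2-allyl-3-isopropoxy-4-methoxy-6-[(E)-1-(3,4,5-trimethoxyphenyl)prop-1-en-2-yl]phenol, via dienylketene 14 (not isolated), via cyclohexadienone 15 (not isolated)
Conditions: PhMe (0.01 M, degassed), reflux (110 °C), Ar
Reagents that add atoms: none
Why: Heating breaks the C1–C4 bond of 13 by conrotatory 4π ring opening to the dienylketene 14, whose ketene carbon then bonds to the distal carbon of the first alkene of the side chain in a thermal disrotatory 6π electrocyclisation (the C3a–C7a bond of the target), and enolisation of cyclohexadienone 15 gives the phenol. The closest known reaction type is the Moore rearrangement of squarate-derived 4-alkenyl-4-alkoxycyclobutenones to hydroquinone monoethers. The benzene ring is closed by this 6π electrocyclisation followed by aromatising tautomerisation, and the ring positions follow from the cyclobutenone: C2 (allyl) becomes C7, C3 (isopropoxy) C6, C4 (methoxy) C5 and the carbonyl carbon C7a. No stereocentre is created, since the quaternary carbon of 13 and the sp3 carbon of 15 both become aromatic. The step needs the ketene geometry with the alkenyl group turned inward, which torquoselective outward rotation of the methoxy donor supplies (the outward isomer can only reclose to 13), and it needs 6π closure to win over 8π closure, which the E alkene next to the ring secures by holding the distal alkene away from the ketene carbon. The allyl group is insulated by its CH2 and cannot join the pericyclic array, and high dilution under argon protects the phenol from acylation by the ketene and from air oxidation.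

Step 6
Reactants: 16 2-allyl-3-isopropoxy-4-methoxy-6-[(E)-1-(3,4,5-trimethoxyphenyl)prop-1-en-2-yl]phenol
Product: 19 7-allyl-6-isopropoxy-5-methoxy-3-methyl-2-(3,4,5-trimethoxyphenyl)benzofuran, via epoxide 17 (not isolated), via hydroxydihydrobenzofuran 18 (not isolated)
Conditions: mCPBA (1.0 equiv), CH2Cl2, −20 → 0 °C; then p-TsOH·H2O (10 mol%), rt
Reagents that add atoms: none
Why: Prilezhaev epoxidation should select the electron-rich trisubstituted aryl alkene over the monosubstituted allyl alkene, acid then opens the oxirane at the benzylic carbon bearing the trimethoxyphenyl group with capture by the neighbouring phenol oxygen (O1–C2, five-membered ring), and E1 dehydration of the tertiary benzylic alcohol is driven by aromatisation to the benzofuran, which erases both transient stereocentres.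

Step 7
Reactants: 19 7-allyl-6-isopropoxy-5-methoxy-3-methyl-2-(3,4,5-trimethoxyphenyl)benzofuran
Product: 21 7-allyl-5-methoxy-3-methyl-2-(3,4,5-trimethoxyphenyl)benzofuran-6-ol, via aryl dichloroborinate 20 (not isolated)
Conditions: BCl3 (2 equiv, 1 M in CH2Cl2), CH2Cl2, −78 → −20 °C; then H2O
Reagents that add atoms: none
Why: BCl3 dealkylation removes a secondary alkyl aryl ether much faster than methyl aryl ethers (SN1-like loss of the isopropyl group from the boron–ether complex), so at low temperature only the isopropyl ether should fall while the four methyl ethers, the allyl group and the benzofuran stay intact.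

**Compound list**

1 | diisopropyl squarate | CC(C)OC1=C(OC(C)C)C(=O)C1=O | starting material
2 | allylmagnesium bromide | C=CC[Mg]Br | starting material
3 | bromomagnesium 1-allyl-2,3-diisopropoxy-4-oxocyclobut-2-en-1-olate (racemic) | C=CCC1(O[Mg]Br)C(OC(C)C)=C(OC(C)C)C1=O | intermediate
4 | 4-allyl-4-hydroxy-2,3-diisopropoxycyclobut-2-en-1-one (racemic) | C=CCC1(O)C(OC(C)C)=C(OC(C)C)C1=O | intermediate
5 | 3-allyl-4-isopropoxycyclobut-3-ene-1,2-dione | C=CCC1=C(OC(C)C)C(=O)C1=O | intermediate
6 | 3,4,5-trimethoxybenzaldehyde | COc1cc(C=O)cc(OC)c1OC | starting material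
7 | propanal | CCC=O | starting material
8 | 3-hydroxy-2-methyl-3-(3,4,5-trimethoxyphenyl)propanal (diastereomer mixture, racemic) | O=CC(C)C(O)c1cc(OC)c(OC)c(OC)c1 | intermediate
9 | (E)-2-methyl-3-(3,4,5-trimethoxyphenyl)prop-2-enal | O=C/C(C)=C/c1cc(OC)c(OC)c(OC)c1 | intermediate
10 | 5-[(1E,3E)-4-iodo-2-methylbuta-1,3-dien-1-yl]-1,2,3-trimethoxybenzene | I/C=C/C(C)=C/c1cc(OC)c(OC)c(OC)c1 | intermediate
11 | [(1E,3E)-3-methyl-4-(3,4,5-trimethoxyphenyl)buta-1,3-dien-1-yl]lithium | [Li]/C=C/C(C)=C/c1cc(OC)c(OC)c(OC)c1 | intermediate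
12 | lithium alkoxide of 2-allyl-4-hydroxy-3-isopropoxy-4-[(1E,3E)-3-methyl-4-(3,4,5-trimethoxyphenyl)buta-1,3-dienyl]cyclobut-2-en-1-one (racemic) | C=CCC1=C(OC(C)C)C(O[Li])(/C=C/C(C)=C/c2cc(OC)c(OC)c(OC)c2)C1=O | intermediate
13 | 2-allyl-3-isopropoxy-4-methoxy-4-[(1E,3E)-3-methyl-4-(3,4,5-trimethoxyphenyl)buta-1,3-dienyl]cyclobut-2-en-1-one (racemic) | C=CCC1=C(OC(C)C)C(OC)(/C=C/C(C)=C/c2cc(OC)c(OC)c(OC)c2)C1=O | intermediate
14 | (3Z,5E,7E)-2-allyl-3-isopropoxy-4-methoxy-7-methyl-8-(3,4,5-trimethoxyphenyl)octa-1,3,5,7-tetraen-1-one (ketene, alkenyl group cis to the ketene carbon) | O=C=C(CC=C)/C(OC(C)C)=C(OC)\C=C\C(C)=C\c1cc(OC)c(OC)c(OC)c1 | intermediate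
15 | 2-allyl-3-isopropoxy-4-methoxy-6-[(E)-1-(3,4,5-trimethoxyphenyl)prop-1-en-2-yl]cyclohexa-2,4-dien-1-one (racemic) | O=C1C(CC=C)=C(OC(C)C)C(OC)=CC1/C(C)=C/c2cc(OC)c(OC)c(OC)c2 | intermediate
16 | 2-allyl-3-isopropoxy-4-methoxy-6-[(E)-1-(3,4,5-trimethoxyphenyl)prop-1-en-2-yl]phenol | C=CCc1c(O)c(/C(C)=C/c2cc(OC)c(OC)c(OC)c2)cc(OC)c1OC(C)C | intermediate
17 | 2-allyl-3-isopropoxy-4-methoxy-6-[(2S*,3S*)-2-methyl-3-(3,4,5-trimethoxyphenyl)oxiran-2-yl]phenol (racemic, aryl groups trans) | C[C@@]1(c2cc(OC)c(OC(C)C)c(CC=C)c2O)O[C@H]1c3cc(OC)c(OC)c(OC)c3 | intermediate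
18 | (2R*,3S*)-7-allyl-6-isopropoxy-5-methoxy-3-methyl-2-(3,4,5-trimethoxyphenyl)-2,3-dihydrobenzofuran-3-ol (racemic, methyl cis to aryl) | C[C@]1(O)c2cc(OC)c(OC(C)C)c(CC=C)c2O[C@@H]1c3cc(OC)c(OC)c(OC)c3 | intermediate
19 | 7-allyl-6-isopropoxy-5-methoxy-3-methyl-2-(3,4,5-trimethoxyphenyl)benzofuran | C=CCc1c(OC(C)C)c(OC)cc2c(C)c(-c3cc(OC)c(OC)c(OC)c3)oc12 | intermediate
20 | 7-allyl-5-methoxy-3-methyl-2-(3,4,5-trimethoxyphenyl)benzofuran-6-yl dichloroborinate | C=CCc1c(OB(Cl)Cl)c(OC)cc2c(C)c(-c3cc(OC)c(OC)c(OC)c3)oc12 | intermediate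
21 | 7-allyl-5-methoxy-3-methyl-2-(3,4,5-trimethoxyphenyl)benzofuran-6-ol | C=CCc1c(O)c(OC)cc2c(C)c(-c3cc(OC)c(OC)c(OC)c3)oc12 | target

**Step count.** Total: 7 steps. Longest linear sequence: 6 steps (steps 2–7, from 6 and 7).

**Steps most likely to fail**

Step 5. Any Z isomer at the alkene next to the four-membered ring would let the distal alkene reach the ketene carbon, so that 8π closure and a slowed 6π closure erode the benzannulation. The fallback sets out from 9 and comes back at 10; it replaces the Takai reaction by a stereospecific syn-hydrometalation that fixes the diene geometry. Corey–Fuchs homologation of 9 (CBr4, PPh3, CH2Cl2, 0 °C) should give 5-[(1E)-4,4-dibromo-2-methylbuta-1,3-dien-1-yl]-1,2,3-trimethoxybenzene F1. Treatment with n-BuLi (2.1 equiv, THF, −78 °C) should convert it into the lithium acetylide F2 and, after aqueous quench, the enyne 1,2,3-trimethoxy-5-[(1E)-2-methylbut-1-en-3-yn-1-yl]benzene F3. Hydrozirconation with Cp2Zr(H)Cl (THF, rt) should give the (E)-alkenylzirconocene chloride F4, and iodinolysis (I2, 0 °C) should return geometrically uniform 10.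

Step 6. The peracid may transfer oxygen to the electron-rich phenol ring or the allyl group, and the oxirane may open at the tertiary carbon and suffer aryl migration before the ring closes. The fallback sets out from 16 and comes back at 18. Ligand-accelerated catalytic osmylation (OsO4 cat., (DHQD)2PHAL, NMO, acetone/H2O, 0 °C) favours the trisubstituted aryl alkene and spares phenols. It should give the triol (1S*,2S*)-2-(3-allyl-2-hydroxy-4-isopropoxy-5-methoxyphenyl)-1-(3,4,5-trimethoxyphenyl)propane-1,2-diol F5. Mitsunobu etherification (PPh3, DIAD, THF, 0 °C) then activates only the secondary benzylic hydroxyl, which the phenol displaces with inversion in a 5-exo-tet closure to give 18 without a carbocation. 18 is dehydrated to 19 with p-TsOH as in step 6.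

Step 4. The basic alkenyllithium may abstract a proton from the doubly allylic CH2 of 5 or add a second time, and the hindered tertiary alkoxide may be captured incompletely by MeOTf. The fallback sets out from 11 and comes back at 13. Transmetalation of 11 with anhydrous CeCl3 (THF, −78 °C) should give the less basic dienylcerium dichloride F6. This should add to 5 to give the cerium alkoxide F7 and, after aqueous work-up, the isolable carbinol 2-allyl-4-hydroxy-3-isopropoxy-4-[(1E,3E)-3-methyl-4-(3,4,5-trimethoxyphenyl)buta-1,3-dienyl]cyclobut-2-en-1-one F8. Separate O-methylation (MeI, Ag2O, K2CO3, MeCN, rt) should then give 13.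

**Further compounds**

F1 | step 5 | 5-[(1E)-4,4-dibromo-2-methylbuta-1,3-dien-1-yl]-1,2,3-trimethoxybenzene | BrC(Br)=C/C(C)=C/c1cc(OC)c(OC)c(OC)c1
F2 | step 5 | lithium (E)-3-methyl-4-(3,4,5-trimethoxyphenyl)but-3-en-1-yn-1-ide | [Li]C#C/C(C)=C/c1cc(OC)c(OC)c(OC)c1
F3 | step 5 | 1,2,3-trimethoxy-5-[(1E)-2-methylbut-1-en-3-yn-1-yl]benzene | C#C/C(C)=C/c1cc(OC)c(OC)c(OC)c1
F4 | step 5 | chlorobis(cyclopentadienyl)[(1E,3E)-3-methyl-4-(3,4,5-trimethoxyphenyl)buta-1,3-dien-1-yl]zirconium | Cl[Zr](/C=C/C(C)=C/c1cc(OC)c(OC)c(OC)c1)(C1C=CC=C1)C1C=CC=C1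
F5 | step 6 | (1S*,2S*)-2-(3-allyl-2-hydroxy-4-isopropoxy-5-methoxyphenyl)-1-(3,4,5-trimethoxyphenyl)propane-1,2-diol | C[C@@](O)([C@@H](O)c1cc(OC)c(OC)c(OC)c1)c1cc(OC)c(OC(C)C)c(CC=C)c1O
F6 | step 4 | dichloro[(1E,3E)-3-methyl-4-(3,4,5-trimethoxyphenyl)buta-1,3-dien-1-yl]cerium | Cl[Ce](Cl)/C=C/C(C)=C/c1cc(OC)c(OC)c(OC)c1
F7 | step 4 | dichlorocerium alkoxide of 2-allyl-4-hydroxy-3-isopropoxy-4-[(1E,3E)-3-methyl-4-(3,4,5-trimethoxyphenyl)buta-1,3-dienyl]cyclobut-2-en-1-one (racemic) | C=CCC1=C(OC(C)C)C(O[Ce](Cl)Cl)(/C=C/C(C)=C/c2cc(OC)c(OC)c(OC)c2)C1=O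
F8 | step 4 | 2-allyl-4-hydroxy-3-isopropoxy-4-[(1E,3E)-3-methyl-4-(3,4,5-trimethoxyphenyl)buta-1,3-dienyl]cyclobut-2-en-1-one (racemic) | C=CCC1=C(OC(C)C)C(O)(/C=C/C(C)=C/c2cc(OC)c(OC)c(OC)c2)C1=O
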